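**Decalin numbering used throughout:** C1 is the quaternary carbon (methyl and acyl), C2 carries the pentadienyl chain, C3=C4 is the ring alkene, C4a/C8a are the ring fusion, C6 carries the ring-B methyl. Ring A is C1–C4, C4a, C8a; ring B is C4a–C8a.

## Analysis of the target

Compound 27 is a 3-acyltetramic acid whose acyl carbon is bonded to the quaternary C1 of a trans-fused 1,2,4a,5,6,7,8,8a-octahydronaphthalene. The decalin has five stereocentres, (1R,2R,4aR,6R,8aS). H4a and H8a are trans; the acyl group on C1 is cis to H8a and trans to the (1E,3E)-pentadienyl group on C2, so the C1 methyl is axial and cis to that chain. The C6 methyl is axial as well, on the same side of ring B as H4a and cis to the C8a–C1 bond. The two remaining stereocentres, (5S) in the pyrrolidine-2,4-dione and (1R) in its 1-hydroxyethyl side chain, are those of L-threonine. Sensitive groups are the tetramic acid (acidic, chelating, epimerisable at C5 under base), the doubly allylic C2–H between the ring alkene and the diene, the diene itself and the free secondary alcohol. The difficulty lies in the quaternary C1 flanked by two stereocentres, and in the axial C6 methyl, which is 1,4 to the nearest other stereocentre (C8a) and has nothing nearby to relay from. The strategy rests on the contiguous triad C8a–C1–C2 of ring A: C1 carries a methyl and a carbonyl group, C2 a carbon substituent trans to that carbonyl. This is the pattern left when an (E)-2-methylbutenedioate adds across C8a and C3 of a diene C3=C4–C4a=C8a built on ring B.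

## Retrosynthetic reasoning

**Tetramic acid.** The ring of 27 is opened at the bond between its acyl-bearing carbon and the ring ketone carbon (Lacey–Dieckmann), giving β-keto amide 26. The amide bond is then cut to β-keto thioester 24 and amino ester 25. This places the base-sensitive heterocycle in the last step and takes both of its stereocentres from 25. The forward reaction must close the ring faster than C5 epimerises.

**Acyl chain on C1.** The bond between the carbinol carbon and the methylene of 23 is cut (aldol), leading back to aldehyde 22, which comes from ester 20 by way of alcohol 21. An aldehyde is chosen because direct acylation chemistry at this neopentyl ester is not realistic, whereas a small enolate will add to a non-enolisable aldehyde.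

**Diene on C2.** The σ-bond between the two alkenes of 20 is cut (cross-coupling) to iodoalkene 19, and the C=C bond of 19 is cut (iodo-olefination) to aldehyde 18. Each alkene is thereby made in a step with its own geometric control, under non-basic or weakly basic conditions that spare the labile C2–H. Aldehyde 18 comes from alcohol 17, and 17 from diester 16 by reducing only the less hindered C2 ester.

**Ring alkene and ring fusion.** C3=C4 of 16 is traced to enol triflate 15 and ketone 13. A ketone at C4 is the natural origin of this alkene, and it also makes C4a epimerisable, so the trans fusion can be set by equilibration of 12 to 13. Ketone 13 comes from silyl enol ether 11.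

**Key disconnection.** In 11 the bonds C8a–C1 and C2–C3 are cut, which removes ring A and gives diene 9 and diester 10. This is chosen because it creates the quaternary C1, C2 and C8a together, derives the trans relationship at C1/C2 from the alkene geometry of 10, and leaves a carbonyl on each of C1, C2 and C4 where the target needs a handle. The forward reaction must be regioselective, place the C1 ester exo, and attack the face of ring B cis to the C6 methyl.

**Diene.** Diene 9 is the silyl dienol ether of enone 8. The ring alkene of 8 is cut (intramolecular Horner–Wadsworth–Emmons) to 7, which comes from 5 by ozonolysis, from 2 by acylation and from bromide 1. The phosphorus-bearing carbon must be the former bromomethylene carbon of 1 itself: counting from it to the alkene carbon that becomes the aldehyde gives six ring atoms. A separate phosphorus-bearing carbon placed between them would close a seven-membered ring. The olefination fixes unambiguously which carbon bears the acetyl group, which enolisation or dehydration of a 3-methylcyclohexanone derivative could not do.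

## Alternatives that were turned down

**Alternative 1:** This plan cuts C4a–C8a and C5–C6, so ring B is formed by an intramolecular Diels–Alder reaction of an open-chain trienone. Its vinyl ketone (C4=O, C4a=C5) is tethered through C3, C2 and C1 to an (E,E)-diene (C8a=C8–C7=C6, with the future C6 methyl as terminal substituent), and ring A closes as the tether ring. Promoted by an alkylaluminium chloride and followed by basic equilibration at C4a, it would give trans-fused octalone A1. In its favour, suprafacial addition to an (E,E)-diene ties C6 to C8a by geometry, and both rings form in one step. On the C6/C8a relationship it is stronger than the chosen plan, which relies there on the facial bias of a remote methyl group. Against it, the quaternary C1 and its neighbour C2 must be built in an open chain before cyclisation, and the facial sense of the cycloaddition then depends on how that quaternary allylic centre orients the diene. The alkene of A1 lies in ring B (C7=C8) and must be hydrogenated, and C3=C4 still has to be made from the C4 ketone as in the chosen route. What the chosen plan offers in exchange is that C1 and C2 arise in the ring-forming step from a commercial achiral diester, with no acyclic quaternary stereocentre to prepare.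

**Alternative 2:** This plan cuts C1–C8a, closing ring A by a Nicholas reaction. A boron Lewis acid ionises a hexacarbonyldicobalt-complexed tertiary propargylic ether and a ring-B silyl enol ether attacks through C8a. Oxidative removal of cobalt and base equilibration at C8a would give the trans-fused ethynyl ketone A2. In its favour, a cobalt-stabilised propargylic cation is one of the few electrophiles that readily forms a bond to a quaternary carbon next to a ring fusion. C3=C4 is present before cyclisation, and the ethynyl group is a compact precursor of the β-keto acyl chain. On both points it is stronger than the chosen plan, which needs two steps for the alkene and four for the chain. Against it, A2 lacks the C6 methyl. Adding it from the C8 ketone requires desaturation, conjugate methyl addition with axial delivery and removal of the C8 oxygen, all in the presence of an alkyne and an alkene and on the ring farthest from any control element. The C1 configuration depends on how methyl and the bulky cobalt cluster distribute in the cyclisation, the precursor needs a Z-alkene and two stereocentres, and cobalt is stoichiometric. The chosen plan brings the C6 methyl in from the chiral pool and sets C1 by alkene geometry.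

**Alternative 3:** This plan cuts C4–C4a and C1=C8a, a desymmetrising Robinson annulation. A cinchona-derived primary amine salt converts 4-methylcyclohexanone A4 into a chiral enamine, which adds to methyl 3-oxopent-4-enoate A5; aldol condensation then gives octalone ester A3. In its favour, it is the shortest and the only catalytic asymmetric entry, from two achiral bulk chemicals, and the C4a/C6 relationship follows from axial attack on the enamine. On cost and on C4a/C6 control it is stronger than the chosen plan. Against it, A3 carries none of the ring-A stereocentres. C8a and the quaternary C1 would need a reductive methylation of the unsaturated β-keto ester. C2 is a ketone carbon in A3 and must become an sp3 carbon bearing the dienyl chain next to a C3=C4 alkene, which requires carbon introduction with transposition of unsaturation. The chosen cycloaddition delivers ring A with carbon substituents on C1 and C2 in the correct relative configuration and a ketone at C4 placed to give C3=C4.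

Key step: step 6

**Remark on the chemistry:** 27 is drawn as its 3-acyl-4-hydroxy tautomer; the other tautomeric and chelated forms are the same compound. Carbanions and enolates made before the next reagent is added, the ozonide and the tetrahedral amide adduct are counted as non-isolated intermediates. Metal alkoxides that are only the salt of a product before work-up are not.

## Route

Step 1
Reactants: 1 (R)-citronellyl bromide [(6R)-8-bromo-2,6-dimethyloct-2-ene]
Product: 2 diethyl [(3R)-3,7-dimethyloct-6-en-1-yl]phosphonate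
Conditions: P(OEt)3 (3 equiv), neat, 150 °C, EtBr distilled off
Reagents that add atoms: triethyl phosphite, CCOP(OCC)OCC
Why: Michaelis–Arbuzov reaction of an unhindered primary bromide; the stereocentre is two carbons away and is not touched.

Step 2
Reactants: 2 diethyl [(3R)-3,7-dimethyloct-6-en-1-yl]phosphonate
Product: 5 diethyl [(5R)-5,9-dimethyl-2-oxodec-8-en-3-yl]phosphonate (both C3 epimers), via lithiated phosphonate 3 (not isolated), via lithium hemiaminal adduct 4 (not isolated)
Conditions: n-BuLi (1.05 equiv), THF, −78 °C; MeC(O)N(OMe)Me (1.2 equiv), −78 → 0 °C; aqueous work-up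
Reagents that add atoms: N-methoxy-N-methylacetamide, CC(=O)N(C)OC
Why: Acylation of an α-lithiated alkylphosphonate with a Weinreb amide; the chelated adduct 4 persists until work-up, so the more acidic β-ketophosphonate never meets the carbanion. The phosphorus-bearing stereocentre forms without control and is erased in step 4.

Step 3
Reactants: 5 diethyl [(5R)-5,9-dimethyl-2-oxodec-8-en-3-yl]phosphonate
Product: 7 diethyl [(5R)-5-methyl-2,8-dioxooctan-3-yl]phosphonate, via ozonide 6 (not isolated)
Conditions: O3, CH2Cl2, −78 °C; Me2S, −78 °C → rt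
Reagents that add atoms: ozone, [O-][O+]=O
Why: Ozonolysis of the electron-rich trisubstituted alkene with reductive work-up; the β-ketophosphonate has no site that ozone attacks under these conditions.

Step 4
Reactants: 7 diethyl [(5R)-5-methyl-2,8-dioxooctan-3-yl]phosphonate
Product: 8 1-[(5R)-5-methylcyclohex-1-en-1-yl]ethan-1-one
Conditions: K2CO3 (3 equiv), 18-crown-6 (0.2 equiv), toluene (0.01 M), 60 °C
Reagents that add atoms: none
Why: Intramolecular Horner–Wadsworth–Emmons olefination; carbonate deprotonates only the doubly activated P–CH–C=O carbon, so the ring closes between the former bromomethylene carbon of 1 and the aldehyde carbon. This should give the six-membered 1-acetylcyclohexene with the methyl group on C5 and no regioisomer.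

Step 5
Reactants: 8 1-[(5R)-5-methylcyclohex-1-en-1-yl]ethan-1-one
Product: 9 tert-butyl(dimethyl){[1-((5R)-5-methylcyclohex-1-en-1-yl)ethenyl]oxy}silane
Conditions: TBSOTf (1.2 equiv), Et3N (2 equiv), CH2Cl2, 0 °C
Reagents that add atoms: tert-butyldimethylsilyl trifluoromethanesulfonate, CC(C)(C)[Si](C)(C)OS(=O)(=O)C(F)(F)F
Why: Soft enolisation of a methyl enone: the O-silylated ketone is deprotonated by the amine at the acetyl methyl group, which gives the cross-conjugated 2-silyloxydiene. The stereocentre is not involved.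

Step 6
Reactants: 9 tert-butyl(dimethyl){[1-((5R)-5-methylcyclohex-1-en-1-yl)ethenyl]oxy}silane; 10 dimethyl mesaconate [dimethyl (2E)-2-methylbut-2-enedioate]
Product: 11 dimethyl (1R,2R,6R,8aS)-4-[(tert-butyldimethylsilyl)oxy]-1,6-dimethyl-1,2,3,5,6,7,8,8a-octahydronaphthalene-1,2-dicarboxylate
Conditions: 10 (3 equiv), toluene (1 M), 2,6-di-tert-butyl-4-methylphenol (1 mol %), sealed tube, 130–140 °C
Reagents that add atoms: none
Why: Thermal Diels–Alder reaction of a 2-silyloxydiene with a trisubstituted (E)-butenedioate, the established reaction type of 1-(1-silyloxyvinyl)cyclohexenes with fumarates and α-methyl acrylates; it is concerted but asynchronous, with the C3–C2 bond leading. The silyloxy group on C4 makes the CH2 terminus C3 the nucleophilic end, which bonds to the unsubstituted, less hindered and more electrophilic alkene carbon of 10 (the future C2), so the methyl-bearing carbon becomes C1 and bonds to the ring terminus C8a. Ring A closes as the six-membered ring of the [4+2] adduct, annulated onto ring B, with both new σ-bonds formed suprafacially on each component. C2 is fixed relative to C1 by the (E)-geometry of 10, which is carried over as the trans relationship of the two esters. C1 is fixed relative to C8a by the orientation of 10: with the C2 ester endo below C4 and the small C1 methyl endo below C4a, the C1 ester is exo and ends cis to H8a, an orientation that α-methyl acceptors tend to adopt because the branched carbonyl avoids the substituted inner diene carbon and its ring methylene C5. C8a is fixed relative to C6 by the face of ring B that is attacked: antiparallel bond formation at C8a on the half-chair with a pseudo-equatorial C6 methyl leads directly to a chair with the new bond cis to that methyl, whereas the other face needs a pseudo-axial methyl or a twist-boat-like approach. The step therefore needs regioselectivity (secured by the silyloxy group and the substitution of 10), exo placement of the C1 ester (secured by the α-methyl group) and attack on the ring-B face cis to the C6 methyl (secured only moderately by the remote stereocentre). Diastereomers from the other face or the other orientation are to be separated by chromatography here or at ketone 13.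

Step 7
Reactants: 11 dimethyl (1R,2R,6R,8aS)-4-[(tert-butyldimethylsilyl)oxy]-1,6-dimethyl-1,2,3,5,6,7,8,8a-octahydronaphthalene-1,2-dicarboxylate
Product: 13 dimethyl (1R,2R,4aS,6R,8aS)-1,6-dimethyl-4-oxodecahydronaphthalene-1,2-dicarboxylate (trans-fused), via cis-fused ketone 12 (not isolated)
Conditions: K2CO3 (1.5 equiv), MeOH, 0 °C → rt
Reagents that add atoms: none
Why: Methanolysis of the silyl enol ether and base equilibration of the α-stereocentre C4a through the enolate. The trans-fused ketone should dominate strongly: each chair form of cis-fused 12 has a syn-diaxial clash (C1 methyl against C5, or C6 methyl against C4), whereas 13 pays only for one axial methyl. C2 is far less acidic and is not expected to epimerise under these conditions.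

Step 8
Reactants: 13 dimethyl (1R,2R,4aS,6R,8aS)-1,6-dimethyl-4-oxodecahydronaphthalene-1,2-dicarboxylate
Product: 15 dimethyl (1R,2R,4aS,6R,8aS)-1,6-dimethyl-4-[(trifluoromethanesulfonyl)oxy]-1,2,4a,5,6,7,8,8a-octahydronaphthalene-1,2-dicarboxylate, via potassium enolate 14 (not isolated)
Conditions: KN(SiMe3)2 (1.1 equiv), THF, −78 °C; PhNTf2 (1.2 equiv), −78 → 0 °C
Reagents that add atoms: N-phenylbis(trifluoromethanesulfonimide), O=S(=O)(N(c1ccccc1)S(=O)(=O)C(F)(F)F)C(F)(F)F
Why: Kinetic deprotonation of a trans-1-decalone-type ketone by a bulky amide removes a proton from the methylene C3 and not from the ring-fusion methine C4a, so C4a keeps its configuration; O-sulfonylation of the enolate gives the C3=C4 enol triflate.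

Step 9
Reactants: 15 dimethyl (1R,2R,4aS,6R,8aS)-1,6-dimethyl-4-[(trifluoromethanesulfonyl)oxy]-1,2,4a,5,6,7,8,8a-octahydronaphthalene-1,2-dicarboxylate
Product: 16 dimethyl (1R,2R,4aR,6R,8aS)-1,6-dimethyl-1,2,4a,5,6,7,8,8a-octahydronaphthalene-1,2-dicarboxylate
Conditions: Pd(OAc)2 (5 mol %), PPh3 (10 mol %), HCO2H (2 equiv), n-Bu3N (3 equiv), DMF, 60 °C
Reagents that add atoms: none
Why: Palladium-catalysed formate reduction of an enol triflate (oxidative addition, formate exchange, decarboxylation, C–H reductive elimination) leaves the alkene where the triflate was; the esters are inert and the amine is too weak a base to move the double bond.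

Step 10
Reactants: 16 dimethyl (1R,2R,4aR,6R,8aS)-1,6-dimethyl-1,2,4a,5,6,7,8,8a-octahydronaphthalene-1,2-dicarboxylate
Product: 17 methyl (1R,2R,4aR,6R,8aS)-2-(hydroxymethyl)-1,6-dimethyl-1,2,4a,5,6,7,8,8a-octahydronaphthalene-1-carboxylate
Conditions: i-Bu2AlH (2.2 equiv), CH2Cl2, −78 °C; aq. potassium sodium tartrate
Reagents that add atoms: none
Why: Hydride reduction that differentiates the two esters by steric access: the secondary C2 ester is reduced to the primary alcohol, while the C1 ester on the quaternary carbon, shielded by the axial methyl, C8 and C2, is expected to survive at low temperature. No base is present that could affect the allylic C2–H.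

Step 11
Reactants: 17 methyl (1R,2R,4aR,6R,8aS)-2-(hydroxymethyl)-1,6-dimethyl-1,2,4a,5,6,7,8,8a-octahydronaphthalene-1-carboxylate
Product: 18 methyl (1R,2R,4aR,6R,8aS)-2-formyl-1,6-dimethyl-1,2,4a,5,6,7,8,8a-octahydronaphthalene-1-carboxylate
Conditions: Dess–Martin periodinane (1.3 equiv), pyridine (3 equiv), CH2Cl2, 0 °C; used at once
Reagents that add atoms: none
Why: Dess–Martin oxidation under buffered, non-basic conditions should give the β,γ-unsaturated aldehyde without epimerisation at C2 or migration of the ring alkene into conjugation.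

Step 12
Reactants: 18 methyl (1R,2R,4aR,6R,8aS)-2-formyl-1,6-dimethyl-1,2,4a,5,6,7,8,8a-octahydronaphthalene-1-carboxylate
Product: 19 methyl (1R,2S,4aR,6R,8aS)-2-[(E)-2-iodoethenyl]-1,6-dimethyl-1,2,4a,5,6,7,8,8a-octahydronaphthalene-1-carboxylate
Conditions: CrCl2 (6 equiv), CHI3 (2 equiv), THF–1,4-dioxane, 0 °C → rt
Reagents that add atoms: iodoform, IC(I)I
Why: Takai olefination: the geminal dichromium reagent adds to the aldehyde and elimination gives the (E)-iodoalkene, with particularly high E-selectivity for α-branched aldehydes. The reagent is not basic, so the labile C2–H is spared; the change of the C2 descriptor is only a change of priorities.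

Step 13
Reactants: 19 methyl (1R,2S,4aR,6R,8aS)-2-[(E)-2-iodoethenyl]-1,6-dimethyl-1,2,4a,5,6,7,8,8a-octahydronaphthalene-1-carboxylate
Product: 20 methyl (1R,2R,4aR,6R,8aS)-1,6-dimethyl-2-[(1E,3E)-penta-1,3-dien-1-yl]-1,2,4a,5,6,7,8,8a-octahydronaphthalene-1-carboxylate
Conditions: (E)-MeCH=CH–B(pin) (1.5 equiv), Pd(PPh3)4 (5 mol %), K3PO4 (3 equiv), THF–H2O, 50 °C
Reagents that add atoms: 4,4,5,5-tetramethyl-2-[(1E)-prop-1-en-1-yl]-1,3,2-dioxaborolane, C/C=C/B1OC(C)(C)C(C)(C)O1
Why: Suzuki–Miyaura coupling of an alkenyl iodide with an alkenylboronate proceeds with retention at both alkenes, so the (1E,3E)-diene is assembled from two geometrically defined halves under a mild phosphate base.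

Step 14
Reactants: 20 methyl (1R,2R,4aR,6R,8aS)-1,6-dimethyl-2-[(1E,3E)-penta-1,3-dien-1-yl]-1,2,4a,5,6,7,8,8a-octahydronaphthalene-1-carboxylate
Product: 21 [(1R,2R,4aR,6R,8aS)-1,6-dimethyl-2-[(1E,3E)-penta-1,3-dien-1-yl]-1,2,4a,5,6,7,8,8a-octahydronaphthalen-1-yl]methanol
Conditions: LiAlH4 (1.5 equiv), THF, 0 °C → rt
Reagents that add atoms: none
Why: The small, strong hydride donor reduces the hindered methyl ester on the quaternary carbon to the primary alcohol; the isolated alkene and the diene are inert.

Step 15
Reactants: 21 [(1R,2R,4aR,6R,8aS)-1,6-dimethyl-2-[(1E,3E)-penta-1,3-dien-1-yl]-1,2,4a,5,6,7,8,8a-octahydronaphthalen-1-yl]methanol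
Product: 22 (1R,2R,4aR,6R,8aS)-1,6-dimethyl-2-[(1E,3E)-penta-1,3-dien-1-yl]-1,2,4a,5,6,7,8,8a-octahydronaphthalene-1-carbaldehyde
Conditions: Dess–Martin periodinane (1.5 equiv), pyridine (3 equiv), CH2Cl2, rt
Reagents that add atoms: none
Why: Dess–Martin oxidation of a neopentyl-type alcohol; the aldehyde has no α-hydrogen and cannot epimerise.

Step 16
Reactants: 22 (1R,2R,4aR,6R,8aS)-1,6-dimethyl-2-[(1E,3E)-penta-1,3-dien-1-yl]-1,2,4a,5,6,7,8,8a-octahydronaphthalene-1-carbaldehyde
Product: 23 S-tert-butyl 3-[(1R,2R,4aR,6R,8aS)-1,6-dimethyl-2-[(1E,3E)-penta-1,3-dien-1-yl]-1,2,4a,5,6,7,8,8a-octahydronaphthalen-1-yl]-3-hydroxypropanethioate (both carbinol epimers)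
Conditions: MeC(O)S-t-Bu (3 equiv), LiN(SiMe3)2 (3 equiv), THF, −78 °C; then 22, −78 → −40 °C; aqueous quench at −40 °C
Reagents that add atoms: S-tert-butyl ethanethioate, CC(=O)SC(C)(C)C
Why: Aldol addition of a small lithium thioester enolate to a non-enolisable aldehyde; the carbinol centre forms without control and is removed in step 17.

Step 17
Reactants: 23 S-tert-butyl 3-[(1R,2R,4aR,6R,8aS)-1,6-dimethyl-2-[(1E,3E)-penta-1,3-dien-1-yl]-1,2,4a,5,6,7,8,8a-octahydronaphthalen-1-yl]-3-hydroxypropanethioate
Product: 24 S-tert-butyl 3-[(1R,2R,4aR,6R,8aS)-1,6-dimethyl-2-[(1E,3E)-penta-1,3-dien-1-yl]-1,2,4a,5,6,7,8,8a-octahydronaphthalen-1-yl]-3-oxopropanethioate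
Conditions: Dess–Martin periodinane (1.5 equiv), CH2Cl2, rt
Reagents that add atoms: none
Why: Dess–Martin oxidation of a β-hydroxy thioester to the β-keto thioester, mild enough for the diene and the doubly allylic C2–H.

Step 18
Reactants: 24 S-tert-butyl 3-[(1R,2R,4aR,6R,8aS)-1,6-dimethyl-2-[(1E,3E)-penta-1,3-dien-1-yl]-1,2,4a,5,6,7,8,8a-octahydronaphthalen-1-yl]-3-oxopropanethioate; 25 L-threonine methyl ester hydrochloride [methyl (2S,3R)-2-amino-3-hydroxybutanoate hydrochloride]
Product: 26 methyl N-{3-[(1R,2R,4aR,6R,8aS)-1,6-dimethyl-2-[(1E,3E)-penta-1,3-dien-1-yl]-1,2,4a,5,6,7,8,8a-octahydronaphthalen-1-yl]-3-oxopropanoyl}-L-threoninate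
Conditions: 25 (1.5 equiv), Et3N (3 equiv), CF3CO2Ag (1.2 equiv), THF, 0 °C → rt
Reagents that add atoms: none
Why: Thiophilic activation of the thioester by the silver salt lets the amine acylate at low temperature; nitrogen reacts far faster than the secondary hydroxyl, and no base strong enough to epimerise the amino ester is present.

Step 19
Reactants: 26 methyl N-{3-[(1R,2R,4aR,6R,8aS)-1,6-dimethyl-2-[(1E,3E)-penta-1,3-dien-1-yl]-1,2,4a,5,6,7,8,8a-octahydronaphthalen-1-yl]-3-oxopropanoyl}-L-threoninate
Product: 27 (5S)-3-{[(1R,2R,4aR,6R,8aS)-1,6-dimethyl-2-[(1E,3E)-penta-1,3-dien-1-yl]-1,2,4a,5,6,7,8,8a-octahydronaphthalen-1-yl]carbonyl}-4-hydroxy-5-[(1R)-1-hydroxyethyl]-1,5-dihydro-2H-pyrrol-2-one (the target)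
Conditions: NaOMe (3 equiv), MeOH, rt, short reaction time; then 1 M HCl to pH 2
Reagents that add atoms: none
Why: Lacey–Dieckmann cyclisation: the β-keto amide anion attacks the methyl ester and closes the pyrrolidine-2,4-dione, whose stabilised anion resists further deprotonation. Brief exposure should leave C5 and the hydroxyethyl centre, both taken from 25, unchanged.

## Compound list

1 | (R)-citronellyl bromide, (6R)-8-bromo-2,6-dimethyloct-2-ene | BrCC[C@H](C)CCC=C(C)C | starting material
2 | diethyl [(3R)-3,7-dimethyloct-6-en-1-yl]phosphonate | CCOP(=O)(OCC)CC[C@H](C)CCC=C(C)C | intermediate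
3 | diethyl [(3R)-1-lithio-3,7-dimethyloct-6-en-1-yl]phosphonate | [Li]C(C[C@H](C)CCC=C(C)C)P(=O)(OCC)OCC | intermediate (not isolated)
4 | lithium alkoxide of diethyl [(5R)-2-hydroxy-2-[methoxy(methyl)amino]-5,9-dimethyldec-8-en-3-yl]phosphonate | CC(O[Li])(N(C)OC)C(C[C@H](C)CCC=C(C)C)P(=O)(OCC)OCC | intermediate (not isolated)
5 | diethyl [(5R)-5,9-dimethyl-2-oxodec-8-en-3-yl]phosphonate, C3 epimers | CC(=O)C(C[C@H](C)CCC=C(C)C)P(=O)(OCC)OCC | intermediate
6 | diethyl [(5R)-7-(5,5-dimethyl-1,2,4-trioxolan-3-yl)-5-methyl-2-oxoheptan-3-yl]phosphonate (ozonide) | CC(=O)C(C[C@H](C)CCC1OOC(C)(C)O1)P(=O)(OCC)OCC | intermediate (not isolated)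
7 | diethyl [(5R)-5-methyl-2,8-dioxooctan-3-yl]phosphonate, C3 epimers | CC(=O)C(C[C@H](C)CCC=O)P(=O)(OCC)OCC | intermediate
8 | 1-[(5R)-5-methylcyclohex-1-en-1-yl]ethan-1-one | CC(=O)C1=CCC[C@@H](C)C1 | intermediate
9 | tert-butyl(dimethyl){[1-((5R)-5-methylcyclohex-1-en-1-yl)ethenyl]oxy}silane | C=C(O[Si](C)(C)C(C)(C)C)C1=CCC[C@@H](C)C1 | intermediate
10 | dimethyl mesaconate, dimethyl (2E)-2-methylbut-2-enedioate | COC(=O)/C=C(\C)C(=O)OC | starting material
11 | dimethyl (1R,2R,6R,8aS)-4-[(tert-butyldimethylsilyl)oxy]-1,6-dimethyl-1,2,3,5,6,7,8,8a-octahydronaphthalene-1,2-dicarboxylate | COC(=O)[C@@H]1CC(O[Si](C)(C)C(C)(C)C)=C2C[C@H](C)CC[C@@H]2[C@@]1(C)C(=O)OC | intermediate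
12 | dimethyl (1R,2R,4aR,6R,8aS)-1,6-dimethyl-4-oxodecahydronaphthalene-1,2-dicarboxylate (cis-fused) | COC(=O)[C@@H]1CC(=O)[C@@H]2C[C@H](C)CC[C@@H]2[C@@]1(C)C(=O)OC | intermediate (not isolated)
13 | dimethyl (1R,2R,4aS,6R,8aS)-1,6-dimethyl-4-oxodecahydronaphthalene-1,2-dicarboxylate (trans-fused) | COC(=O)[C@@H]1CC(=O)[C@H]2C[C@H](C)CC[C@@H]2[C@@]1(C)C(=O)OC | intermediate
14 | potassium (1R,2R,4aS,6R,8aS)-1,2-bis(methoxycarbonyl)-1,6-dimethyl-1,2,4a,5,6,7,8,8a-octahydronaphthalen-4-olate | [K+].COC(=O)[C@@H]1C=C([O-])[C@H]2C[C@H](C)CC[C@@H]2[C@@]1(C)C(=O)OC | intermediate (not isolated)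
15 | dimethyl (1R,2R,4aS,6R,8aS)-1,6-dimethyl-4-[(trifluoromethanesulfonyl)oxy]-1,2,4a,5,6,7,8,8a-octahydronaphthalene-1,2-dicarboxylate | COC(=O)[C@@H]1C=C(OS(=O)(=O)C(F)(F)F)[C@H]2C[C@H](C)CC[C@@H]2[C@@]1(C)C(=O)OC | intermediate
16 | dimethyl (1R,2R,4aR,6R,8aS)-1,6-dimethyl-1,2,4a,5,6,7,8,8a-octahydronaphthalene-1,2-dicarboxylate | COC(=O)[C@@H]1C=C[C@H]2C[C@H](C)CC[C@@H]2[C@@]1(C)C(=O)OC | intermediate
17 | methyl (1R,2R,4aR,6R,8aS)-2-(hydroxymethyl)-1,6-dimethyl-1,2,4a,5,6,7,8,8a-octahydronaphthalene-1-carboxylate | OC[C@@H]1C=C[C@H]2C[C@H](C)CC[C@@H]2[C@@]1(C)C(=O)OC | intermediate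
18 | methyl (1R,2R,4aR,6R,8aS)-2-formyl-1,6-dimethyl-1,2,4a,5,6,7,8,8a-octahydronaphthalene-1-carboxylate | O=C[C@@H]1C=C[C@H]2C[C@H](C)CC[C@@H]2[C@@]1(C)C(=O)OC | intermediate
19 | methyl (1R,2S,4aR,6R,8aS)-2-[(E)-2-iodoethenyl]-1,6-dimethyl-1,2,4a,5,6,7,8,8a-octahydronaphthalene-1-carboxylate | I/C=C/[C@@H]1C=C[C@H]2C[C@H](C)CC[C@@H]2[C@@]1(C)C(=O)OC | intermediate
20 | methyl (1R,2R,4aR,6R,8aS)-1,6-dimethyl-2-[(1E,3E)-penta-1,3-dien-1-yl]-1,2,4a,5,6,7,8,8a-octahydronaphthalene-1-carboxylate | C/C=C/C=C/[C@@H]1C=C[C@H]2C[C@H](C)CC[C@@H]2[C@@]1(C)C(=O)OC | intermediate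
21 | [(1R,2R,4aR,6R,8aS)-1,6-dimethyl-2-[(1E,3E)-penta-1,3-dien-1-yl]-1,2,4a,5,6,7,8,8a-octahydronaphthalen-1-yl]methanol | C/C=C/C=C/[C@@H]1C=C[C@H]2C[C@H](C)CC[C@@H]2[C@@]1(C)CO | intermediate
22 | (1R,2R,4aR,6R,8aS)-1,6-dimethyl-2-[(1E,3E)-penta-1,3-dien-1-yl]-1,2,4a,5,6,7,8,8a-octahydronaphthalene-1-carbaldehyde | C/C=C/C=C/[C@@H]1C=C[C@H]2C[C@H](C)CC[C@@H]2[C@@]1(C)C=O | intermediate
23 | S-tert-butyl 3-[(1R,2R,4aR,6R,8aS)-1,6-dimethyl-2-[(1E,3E)-penta-1,3-dien-1-yl]-1,2,4a,5,6,7,8,8a-octahydronaphthalen-1-yl]-3-hydroxypropanethioate, carbinol epimers | C/C=C/C=C/[C@@H]1C=C[C@H]2C[C@H](C)CC[C@@H]2[C@@]1(C)C(O)CC(=O)SC(C)(C)C | intermediate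
24 | S-tert-butyl 3-[(1R,2R,4aR,6R,8aS)-1,6-dimethyl-2-[(1E,3E)-penta-1,3-dien-1-yl]-1,2,4a,5,6,7,8,8a-octahydronaphthalen-1-yl]-3-oxopropanethioate | C/C=C/C=C/[C@@H]1C=C[C@H]2C[C@H](C)CC[C@@H]2[C@@]1(C)C(=O)CC(=O)SC(C)(C)C | intermediate
25 | L-threonine methyl ester hydrochloride, methyl (2S,3R)-2-amino-3-hydroxybutanoate hydrochloride | Cl.COC(=O)[C@@H](N)[C@@H](C)O | starting material
26 | methyl N-{3-[(1R,2R,4aR,6R,8aS)-1,6-dimethyl-2-[(1E,3E)-penta-1,3-dien-1-yl]-1,2,4a,5,6,7,8,8a-octahydronaphthalen-1-yl]-3-oxopropanoyl}-L-threoninate | C/C=C/C=C/[C@@H]1C=C[C@H]2C[C@H](C)CC[C@@H]2[C@@]1(C)C(=O)CC(=O)N[C@H](C(=O)OC)[C@@H](C)O | intermediate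
27 | (5S)-3-{[(1R,2R,4aR,6R,8aS)-1,6-dimethyl-2-[(1E,3E)-penta-1,3-dien-1-yl]-1,2,4a,5,6,7,8,8a-octahydronaphthalen-1-yl]carbonyl}-4-hydroxy-5-[(1R)-1-hydroxyethyl]-1,5-dihydro-2H-pyrrol-2-one | C/C=C/C=C/[C@@H]1C=C[C@H]2C[C@H](C)CC[C@@H]2[C@@]1(C)C(=O)C1=C(O)[C@H]([C@@H](C)O)NC1=O | target

## Step count and least certain steps

Total: 19 steps. Longest linear sequence: 19 steps (1 to 27); 10 and 25 are bought and enter in steps 6 and 18.

**Step 6 (key step).** What may go wrong: weak discrimination between the two faces of ring B by the remote C6 methyl, and competition from the orientation with the C1 ester endo, which would invert C1 and C2 relative to C8a. Slow reaction of the trisubstituted dienophile would add thermal loss of the diene. Fallback, from 9 and back at 13: the same ring construction under catalyst control with an α-methyl enal. Diene 9 is combined with methyl (2E)-3-methyl-4-oxobut-2-enoate F1 in CH2Cl2 at −78 °C. The catalyst is 1-(2-methylphenyl)-3,3-diphenyltetrahydro-1H,3H-pyrrolo[1,2-c][1,3,2]oxazaborole, N-protonated with HN(SO2CF3)2 (10–20 mol %), in the enantiomer that favours the same face as the C6 methyl. Formyl coordination keeps the regiochemistry (C3 to the ester-bearing CH, the formyl-bearing carbon to C8a), and α-methyl enals are the substrates for which this catalyst class gives formyl-exo adducts. The product, methyl (1R,2R,6R,8aS)-4-[(tert-butyldimethylsilyl)oxy]-1-formyl-1,6-dimethyl-1,2,3,5,6,7,8,8a-octahydronaphthalene-2-carboxylate F2, is methanolysed and equilibrated as in step 7 to methyl (1R,2R,4aS,6R,8aS)-1-formyl-1,6-dimethyl-4-oxodecahydronaphthalene-2-carboxylate F3. Oxidation with NaClO2/NaH2PO4/2-methylbut-2-ene gives (1R,2R,4aS,6R,8aS)-2-(methoxycarbonyl)-1,6-dimethyl-4-oxodecahydronaphthalene-1-carboxylic acid F4, and Me3SiCHN2 in MeOH–toluene converts it into 13.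

**Step 10.** What may go wrong: incomplete discrimination between the two esters (over-reduction at C1), or lactonisation of the hydroxy ester onto the C1 ester during work-up. Fallback, from 16 and back at 17: chemoselective hydrolysis instead of hydride discrimination. Me3SnOH in 1,2-dichloroethane at 80 °C should cleave only the less hindered C2 ester without epimerisation, giving (1R,2R,4aR,6R,8aS)-1-(methoxycarbonyl)-1,6-dimethyl-1,2,4a,5,6,7,8,8a-octahydronaphthalene-2-carboxylic acid F5. Isobutyl chloroformate and N-methylmorpholine in THF at −15 °C convert it into the isobutyl carbonic mixed anhydride F6, which NaBH4 reduces to 17.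

**Step 12.** What may go wrong: epimerisation at C2 or migration of the C3=C4 alkene into conjugation while the β,γ-unsaturated aldehyde 18 is made and handled, and erosion of the E-selectivity. Fallback, from 17 and back at 20: the aldehyde is avoided by reversing the polarity. Mitsunobu reaction of 17 with 1-phenyl-1H-tetrazole-5-thiol (PPh3, diisopropyl azodicarboxylate, THF) gives methyl (1R,2R,4aR,6R,8aS)-1,6-dimethyl-2-{[(1-phenyl-1H-tetrazol-5-yl)sulfanyl]methyl}-1,2,4a,5,6,7,8,8a-octahydronaphthalene-1-carboxylate F7. Oxidation with H2O2 and (NH4)6Mo7O24 in EtOH gives methyl (1R,2R,4aR,6R,8aS)-1,6-dimethyl-2-{[(1-phenyl-1H-tetrazol-5-yl)sulfonyl]methyl}-1,2,4a,5,6,7,8,8a-octahydronaphthalene-1-carboxylate F8. Julia–Kocienski olefination of F8 with KN(SiMe3)2 and (E)-but-2-enal in 1,2-dimethoxyethane at −60 °C gives 20 directly.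

**Step 16.** What may go wrong: failure of the enolate to add to the aldehyde on a quaternary carbon flanked by two substituted carbons, or retro-aldol cleavage on warming. Fallback, from 22 and back at 26: Roskamp homologation with ethyl diazoacetate and SnCl2 (10 mol %) in CH2Cl2 gives ethyl 3-[(1R,2R,4aR,6R,8aS)-1,6-dimethyl-2-[(1E,3E)-penta-1,3-dien-1-yl]-1,2,4a,5,6,7,8,8a-octahydronaphthalen-1-yl]-3-oxopropanoate F9 in one step. Heating F9 with 25 and Et3N in toluene at reflux (aminolysis through the acylketene) gives 26.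

**Step 19.** What may go wrong: epimerisation at C5 of the heterocycle under alkoxide, and fragmentation or acyl transfer involving the unprotected secondary hydroxyl. Fallback, from 24 and 25 and back at 27: the hydroxyl is carried as a silyl ether. TBSCl and imidazole in DMF convert 25 into methyl O-(tert-butyldimethylsilyl)-L-threoninate F10. Coupling of F10 with 24 (CF3CO2Ag, Et3N, THF) gives methyl O-(tert-butyldimethylsilyl)-N-{3-[(1R,2R,4aR,6R,8aS)-1,6-dimethyl-2-[(1E,3E)-penta-1,3-dien-1-yl]-1,2,4a,5,6,7,8,8a-octahydronaphthalen-1-yl]-3-oxopropanoyl}-L-threoninate F11. Cyclisation with KOt-Bu in t-BuOH gives (5S)-5-[(1R)-1-{[tert-butyl(dimethyl)silyl]oxy}ethyl]-3-{[(1R,2R,4aR,6R,8aS)-1,6-dimethyl-2-[(1E,3E)-penta-1,3-dien-1-yl]-1,2,4a,5,6,7,8,8a-octahydronaphthalen-1-yl]carbonyl}-4-hydroxy-1,5-dihydro-2H-pyrrol-2-one F12, and HF·pyridine in THF releases 27.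

## Further compounds

F1 | step 6 | methyl (2E)-3-methyl-4-oxobut-2-enoate | COC(=O)/C=C(\C)C=O
F2 | step 6 | methyl (1R,2R,6R,8aS)-4-[(tert-butyldimethylsilyl)oxy]-1-formyl-1,6-dimethyl-1,2,3,5,6,7,8,8a-octahydronaphthalene-2-carboxylate | COC(=O)[C@@H]1CC(O[Si](C)(C)C(C)(C)C)=C2C[C@H](C)CC[C@@H]2[C@@]1(C)C=O
F3 | step 6 | methyl (1R,2R,4aS,6R,8aS)-1-formyl-1,6-dimethyl-4-oxodecahydronaphthalene-2-carboxylate | COC(=O)[C@@H]1CC(=O)[C@H]2C[C@H](C)CC[C@@H]2[C@@]1(C)C=O
F4 | step 6 | (1R,2R,4aS,6R,8aS)-2-(methoxycarbonyl)-1,6-dimethyl-4-oxodecahydronaphthalene-1-carboxylic acid | COC(=O)[C@@H]1CC(=O)[C@H]2C[C@H](C)CC[C@@H]2[C@@]1(C)C(=O)O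
F5 | step 10 | (1R,2R,4aR,6R,8aS)-1-(methoxycarbonyl)-1,6-dimethyl-1,2,4a,5,6,7,8,8a-octahydronaphthalene-2-carboxylic acid | OC(=O)[C@@H]1C=C[C@H]2C[C@H](C)CC[C@@H]2[C@@]1(C)C(=O)OC
F6 | step 10 | isobutyl carbonic mixed anhydride of F5 | CC(C)COC(=O)OC(=O)[C@@H]1C=C[C@H]2C[C@H](C)CC[C@@H]2[C@@]1(C)C(=O)OC
F7 | step 12 | methyl (1R,2R,4aR,6R,8aS)-1,6-dimethyl-2-{[(1-phenyl-1H-tetrazol-5-yl)sulfanyl]methyl}-1,2,4a,5,6,7,8,8a-octahydronaphthalene-1-carboxylate | c1ccc(cc1)-n1nnnc1SC[C@@H]1C=C[C@H]2C[C@H](C)CC[C@@H]2[C@@]1(C)C(=O)OC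
F8 | step 12 | methyl (1R,2R,4aR,6R,8aS)-1,6-dimethyl-2-{[(1-phenyl-1H-tetrazol-5-yl)sulfonyl]methyl}-1,2,4a,5,6,7,8,8a-octahydronaphthalene-1-carboxylate | O=S(=O)(C[C@@H]1C=C[C@H]2C[C@H](C)CC[C@@H]2[C@@]1(C)C(=O)OC)c1nnnn1-c1ccccc1
F9 | step 16 | ethyl 3-[(1R,2R,4aR,6R,8aS)-1,6-dimethyl-2-[(1E,3E)-penta-1,3-dien-1-yl]-1,2,4a,5,6,7,8,8a-octahydronaphthalen-1-yl]-3-oxopropanoate | C/C=C/C=C/[C@@H]1C=C[C@H]2C[C@H](C)CC[C@@H]2[C@@]1(C)C(=O)CC(=O)OCC
F10 | step 19 | methyl O-(tert-butyldimethylsilyl)-L-threoninate | COC(=O)[C@@H](N)[C@@H](C)O[Si](C)(C)C(C)(C)C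
F11 | step 19 | methyl O-(tert-butyldimethylsilyl)-N-{3-[(1R,2R,4aR,6R,8aS)-1,6-dimethyl-2-[(1E,3E)-penta-1,3-dien-1-yl]-1,2,4a,5,6,7,8,8a-octahydronaphthalen-1-yl]-3-oxopropanoyl}-L-threoninate | C/C=C/C=C/[C@@H]1C=C[C@H]2C[C@H](C)CC[C@@H]2[C@@]1(C)C(=O)CC(=O)N[C@H](C(=O)OC)[C@@H](C)O[Si](C)(C)C(C)(C)C
F12 | step 19 | (5S)-5-[(1R)-1-{[tert-butyl(dimethyl)silyl]oxy}ethyl]-3-{[(1R,2R,4aR,6R,8aS)-1,6-dimethyl-2-[(1E,3E)-penta-1,3-dien-1-yl]-1,2,4a,5,6,7,8,8a-octahydronaphthalen-1-yl]carbonyl}-4-hydroxy-1,5-dihydro-2H-pyrrol-2-one | C/C=C/C=C/[C@@H]1C=C[C@H]2C[C@H](C)CC[C@@H]2[C@@]1(C)C(=O)C1=C(O)[C@H]([C@@H](C)O[Si](C)(C)C(C)(C)C)NC1=O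
A1 | alternative 1 | methyl 2-{[(4-methoxybenzyl)oxy]methyl}-1,6-dimethyl-4-oxo-1,2,3,4,4a,5,6,8a-octahydronaphthalene-1-carboxylate, trans-fused, configured as in the target | COc1ccc(COC[C@@H]3CC(=O)[C@H]2C[C@H](C)C=C[C@@H]2[C@@]3(C)C(=O)OC)cc1
A2 | alternative 2 | 8-ethynyl-7-{[(4-methoxybenzyl)oxy]methyl}-8-methyl-3,4,4a,7,8,8a-hexahydronaphthalen-1(2H)-one, trans-fused, configured as in the target | COc1ccc(COC[C@@H]3C=C[C@H]2CCCC(=O)[C@@H]2[C@@]3(C)C#C)cc1
A3 | alternative 3 | methyl 6-methyl-2-oxo-2,3,4,4a,5,6,7,8-octahydronaphthalene-1-carboxylate, C4a and C6 as in the target | COC(=O)C1=C2CC[C@@H](C)C[C@@H]2CCC1=O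
A4 | alternative 3 | 4-methylcyclohexanone | CC1CCC(=O)CC1
A5 | alternative 3 | methyl 3-oxopent-4-enoate | C=CC(=O)CC(=O)OC
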